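The tridepside is disconnected at three aryl C–O bonds: the hydroxyls at C6 of ring A and at C2 of rings B and C. Each ring carries its ester carbonyl at C1 flanked by a methyl group and exactly one C–H, so one ruthenium-catalysed, carbonyl-directed oxygenation of a triester lacking these hydroxyls should install all three phenols at once, without any ring closure. The precursor is a linear triester assembled from mono-phenolic, mono-ortho-substituted acids by two unhindered acylations. Ring A carries its C4 oxygen as a benzyl carbonate and ring C its carboxyl as a benzyl ester, so that a single hydrogenolysis after the oxidation releases the natural product.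

Key step: step 8

Remark: rings are lettered A (methoxy ring), B (middle) and C (acid terminus); C1 is always the carbonyl-bearing carbon, and rings B and C are numbered as in the target (hydroxyl C2, ester oxygen C4, methyl C6) even where a systematic name numbers them the other way; 4-(benzyloxy)-3-methoxybenzoic acid is assumed to be purchasable.

Step 1
Reactants: 1 4-(benzyloxy)-3-methoxybenzoic acid
Product: 3 4-(benzyloxy)-3-methoxy-2-methylbenzoic acid, via dilithio benzoate 2 (not isolated)
Conditions: lithium 2,2,6,6-tetramethylpiperidide (from n-BuLi and 2,2,6,6-tetramethylpiperidine, 4 equiv), THF, 0 °C; then cannulated into MeI, THF, −78 °C to rt; aq. HCl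
Reagents that add atoms: iodomethane, CI
Why: Directed ortho-metalation, in which the lithium carboxylate and the C3 methoxy group jointly acidify C2–H so that the hindered amide base should remove it in preference to the singly activated C5 and C6 hydrogens, and the aryllithium is then methylated (inverse addition limits lateral metalation of the new methyl group).

Step 2
Reactants: 3 4-(benzyloxy)-3-methoxy-2-methylbenzoic acid
Product: 4 4-hydroxy-3-methoxy-2-methylbenzoic acid
Conditions: H2 (1 atm), Pd/C, EtOAc/MeOH, rt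
Reagents that add atoms: none
Why: Catalytic hydrogenolysis of the aryl benzyl ether, to which the acid, methoxy and methyl groups are inert.

Step 3
Reactants: 4 4-hydroxy-3-methoxy-2-methylbenzoic acid
Product: 5 4-{[(benzyloxy)carbonyl]oxy}-3-methoxy-2-methylbenzoic acid
Conditions: benzyl chloroformate (1.1 equiv), NaOH (2 equiv, aq.), acetone/H2O, 0 °C; then HCl to pH 2
Reagents that add atoms: benzyl chloroformate, O=C(Cl)OCc1ccccc1
Why: Schotten–Baumann acylation in which the phenoxide is far more nucleophilic than the carboxylate, any mixed anhydride at the carboxylate is hydrolysed back, and no excess hydroxide remains to attack the new aryl carbonate.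

Step 4
Reactants: 5 4-{[(benzyloxy)carbonyl]oxy}-3-methoxy-2-methylbenzoic acid; 6 4-hydroxy-2-methylbenzaldehyde
Product: 8 4-formyl-3-methylphenyl 4-{[(benzyloxy)carbonyl]oxy}-3-methoxy-2-methylbenzoate, via acid chloride 7 (not isolated)
Conditions: (COCl)2, DMF (cat.), CH2Cl2, 0 °C to rt; concentrate; then 6, Et3N, CH2Cl2, 0 °C
Reagents that add atoms: none
Why: Acyl chloride formation followed by base-mediated O-acylation of the only phenol present; the acid has a single ortho substituent and the aldehyde is a latent carboxyl that cannot self-condense.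

Step 5
Reactants: 8 4-formyl-3-methylphenyl 4-{[(benzyloxy)carbonyl]oxy}-3-methoxy-2-methylbenzoate
Product: 9 4-[(4-{[(benzyloxy)carbonyl]oxy}-3-methoxy-2-methylbenzoyl)oxy]-2-methylbenzoic acid
Conditions: NaClO2, NaH2PO4, 2-methyl-2-butene, t-BuOH/THF/H2O, 0 °C to rt
Reagents that add atoms: sodium chlorite (NaClO2), [Na+].[O-]Cl=O
Why: Pinnick oxidation of the aryl aldehyde under buffered, weakly acidic conditions that should leave the aryl ester and carbonate intact, with the alkene scavenging hypochlorous acid before it can chlorinate ring A.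

Step 6
Reactants: 10 4-hydroxy-2-methylbenzoic acid
Product: 11 benzyl 4-hydroxy-2-methylbenzoate
Conditions: BnBr, KHCO3, DMF, 40 °C
Reagents that add atoms: benzyl bromide, BrCc1ccccc1
Why: SN2 alkylation of the carboxylate; hydrogencarbonate deprotonates the acid but not the phenol, so the phenol should stay free for the next acylation.

Step 7
Reactants: 9 4-[(4-{[(benzyloxy)carbonyl]oxy}-3-methoxy-2-methylbenzoyl)oxy]-2-methylbenzoic acid; 11 benzyl 4-hydroxy-2-methylbenzoate
Product: 13 benzyl 4-({4-[(4-{[(benzyloxy)carbonyl]oxy}-3-methoxy-2-methylbenzoyl)oxy]-2-methylbenzoyl}oxy)-2-methylbenzoate, via acid chloride 12 (not isolated)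
Conditions: (COCl)2, DMF (cat.), CH2Cl2, 0 °C to rt; concentrate; then 11, Et3N, CH2Cl2, 0 °C
Reagents that add atoms: none
Why: The same acyl chloride esterification as in step 4; the acyl chloride is far more electrophilic than the aryl ester and carbonate already present, so the phenol of 11 should be acylated without acyl scrambling at 0 °C.

Step 8
Reactants: 13 benzyl 4-({4-[(4-{[(benzyloxy)carbonyl]oxy}-3-methoxy-2-methylbenzoyl)oxy]-2-methylbenzoyl}oxy)-2-methylbenzoate
Product: 15 benzyl 2-hydroxy-4-({2-hydroxy-4-[(4-{[(benzyloxy)carbonyl]oxy}-6-hydroxy-3-methoxy-2-methylbenzoyl)oxy]-6-methylbenzoyl}oxy)-6-methylbenzoate, via tris(trifluoroacetate) 14 (not isolated)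
Conditions: [RuCl2(p-cymene)]2 (10 mol %), PhI(OCOCF3)2 (4.5 equiv), TFA/TFAA, DCE, 50–60 °C; then NaHCO3 (aq.), THF/MeOH, 0 °C
Reagents that add atoms: [bis(trifluoroacetoxy)iodo]benzene, O=C(OI(OC(=O)C(F)(F)F)c1ccccc1)C(F)(F)F
Why: Proposed new method: each aroyl carbonyl oxygen is expected to bind the cationic divalent ruthenium trifluoroacetate formed from [RuCl2(p-cymene)]2, carboxylate-assisted C–H cleavage then gives a five-membered ruthenacycle, PhI(OCOCF3)2 oxidises it to a tetravalent ruthenium aryl species and C–O reductive elimination releases the aryl trifluoroacetate, the cycle running once on each ring. The closest known reaction type is the ruthenium-catalysed, ester-directed ortho-hydroxylation of alkyl benzoates with hypervalent iodine or persulfate oxidants in TFA/TFAA; new here are aryl esters as directing groups and three sites oxidised in one operation. No ring is closed and no stereocentre is formed. Site selectivity is needed on every ring and comes from the substitution pattern: each C1 carbonyl has a methyl group on one ortho carbon and a single C–H on the other (C6 of ring A, C2 of rings B and C), the five-membered metallacycle on the acyl side is favoured over six-membered ones through an aryloxy or carbonate oxygen, and on ring A C6 is also para to the C3 methoxy group, so undirected electrophilic oxygenation would point to the same carbon. TFAA should keep each new phenol as its trifluoroacetate until the hydrogencarbonate work-up, which shields the hydroquinone-type oxygen pattern of ring A from the oxidant, and the ester links insulate the rings electronically, so the earlier oxygenations should not slow the last. The benzyl carbonate keeps ring A electron-poor, and it and the benzyl ester would still converge on the target if partly lost to acid.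

Step 9
Reactants: 15 benzyl 2-hydroxy-4-({2-hydroxy-4-[(4-{[(benzyloxy)carbonyl]oxy}-6-hydroxy-3-methoxy-2-methylbenzoyl)oxy]-6-methylbenzoyl}oxy)-6-methylbenzoate
Product: 16 4-({4-[(4,6-dihydroxy-3-methoxy-2-methylbenzoyl)oxy]-2-hydroxy-6-methylbenzoyl}oxy)-2-hydroxy-6-methylbenzoic acid (target)
Conditions: H2 (1 atm), Pd/C, THF/EtOAc, rt
Reagents that add atoms: none
Why: Hydrogenolysis cleaves both benzylic C–O bonds, the ester giving the acid and the carbonate falling apart to the ring A phenol, toluene and CO2, while the hindered, hydrogen-bonded aryl ester links are inert to H2 and Pd/C under neutral conditions.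

Compound list
1 | 4-(benzyloxy)-3-methoxybenzoic acid | COc1cc(C(=O)O)ccc1OCc1ccccc1 | starting material
2 | lithium 4-(benzyloxy)-2-lithio-3-methoxybenzoate | [Li]c1c(OC)c(OCc2ccccc2)ccc1C(=O)O[Li] | intermediate
3 | 4-(benzyloxy)-3-methoxy-2-methylbenzoic acid | COc1c(OCc2ccccc2)ccc(C(=O)O)c1C | intermediate
4 | 4-hydroxy-3-methoxy-2-methylbenzoic acid | COc1c(O)ccc(C(=O)O)c1C | intermediate
5 | 4-{[(benzyloxy)carbonyl]oxy}-3-methoxy-2-methylbenzoic acid | COc1c(OC(=O)OCc2ccccc2)ccc(C(=O)O)c1C | intermediate
6 | 4-hydroxy-2-methylbenzaldehyde | Cc1cc(O)ccc1C=O | starting material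
7 | 4-{[(benzyloxy)carbonyl]oxy}-3-methoxy-2-methylbenzoyl chloride | COc1c(OC(=O)OCc2ccccc2)ccc(C(Cl)=O)c1C | intermediate
8 | 4-formyl-3-methylphenyl 4-{[(benzyloxy)carbonyl]oxy}-3-methoxy-2-methylbenzoate | COc1c(OC(=O)OCc2ccccc2)ccc(C(=O)Oc2cc(C)c(C=O)cc2)c1C | intermediate
9 | 4-[(4-{[(benzyloxy)carbonyl]oxy}-3-methoxy-2-methylbenzoyl)oxy]-2-methylbenzoic acid | COc1c(OC(=O)OCc2ccccc2)ccc(C(=O)Oc2cc(C)c(C(=O)O)cc2)c1C | intermediate
10 | 4-hydroxy-2-methylbenzoic acid | Cc1cc(O)ccc1C(=O)O | starting material
11 | benzyl 4-hydroxy-2-methylbenzoate | Cc1cc(O)ccc1C(=O)OCc1ccccc1 | intermediate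
12 | 4-[(4-{[(benzyloxy)carbonyl]oxy}-3-methoxy-2-methylbenzoyl)oxy]-2-methylbenzoyl chloride | COc1c(OC(=O)OCc2ccccc2)ccc(C(=O)Oc2cc(C)c(C(Cl)=O)cc2)c1C | intermediate
13 | benzyl 4-({4-[(4-{[(benzyloxy)carbonyl]oxy}-3-methoxy-2-methylbenzoyl)oxy]-2-methylbenzoyl}oxy)-2-methylbenzoate | COc1c(OC(=O)OCc2ccccc2)ccc(C(=O)Oc2cc(C)c(C(=O)Oc3cc(C)c(C(=O)OCc4ccccc4)cc3)cc2)c1C | intermediate
14 | tris(trifluoroacetate) of 15 at the three new aryl oxygens | COc1c(OC(=O)OCc2ccccc2)cc(OC(=O)C(F)(F)F)c(C(=O)Oc2cc(C)c(C(=O)Oc3cc(C)c(C(=O)OCc4ccccc4)c(OC(=O)C(F)(F)F)c3)c(OC(=O)C(F)(F)F)c2)c1C | intermediate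
15 | benzyl 2-hydroxy-4-({2-hydroxy-4-[(4-{[(benzyloxy)carbonyl]oxy}-6-hydroxy-3-methoxy-2-methylbenzoyl)oxy]-6-methylbenzoyl}oxy)-6-methylbenzoate | COc1c(OC(=O)OCc2ccccc2)cc(O)c(C(=O)Oc2cc(C)c(C(=O)Oc3cc(C)c(C(=O)OCc4ccccc4)c(O)c3)c(O)c2)c1C | intermediate
16 | 4-({4-[(4,6-dihydroxy-3-methoxy-2-methylbenzoyl)oxy]-2-hydroxy-6-methylbenzoyl}oxy)-2-hydroxy-6-methylbenzoic acid | COc1c(O)cc(O)c(C(=O)Oc2cc(C)c(C(=O)Oc3cc(C)c(C(=O)O)c(O)c3)c(O)c2)c1C | target

Total step count: 9. Longest linear sequence: 8 steps (steps 1 to 5 and 7 to 9); step 6 is a one-step side branch.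

Steps most likely to fail

Step 8. The oxygenation may stop at mixtures of mono- and di-hydroxylated triesters, because aryl esters bind ruthenium more weakly than alkyl esters. Metalation through an aryloxy or carbonate oxygen may compete, and ring A may be oxidised further once its C6 oxygen is in place. The fallback brings the ortho hydroxyls in with the building blocks, by known chemistry only. It sets out from acid 3. Pd(OAc)2-catalysed, carboxylate-directed ortho-hydroxylation (KOAc, benzoquinone, O2, DMA, 115 °C) would give 4-(benzyloxy)-6-hydroxy-3-methoxy-2-methylbenzoic acid F1. Condensation with commercial 2,4-dihydroxy-6-methylbenzaldehyde at its non-chelated C4 hydroxyl (TFAA, toluene, rt) would give 4-formyl-3-hydroxy-5-methylphenyl 4-(benzyloxy)-6-hydroxy-3-methoxy-2-methylbenzoate F2. Chlorite oxidation (NaClO2, NaH2PO4, excess 2-methyl-2-butene) would give 4-{[4-(benzyloxy)-6-hydroxy-3-methoxy-2-methylbenzoyl]oxy}-2-hydroxy-6-methylbenzoic acid F3. A second TFAA-mediated condensation, with benzyl 2,4-dihydroxy-6-methylbenzoate F4 (from commercial 2,4-dihydroxy-6-methylbenzoic acid, BnBr, KHCO3, DMF), would give benzyl 4-[(4-{[4-(benzyloxy)-6-hydroxy-3-methoxy-2-methylbenzoyl]oxy}-2-hydroxy-6-methylbenzoyl)oxy]-2-hydroxy-6-methylbenzoate F5. Hydrogenolysis (H2, Pd/C) of both benzyl groups returns to the route at target 16.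

Step 1. Metalation may occur at the benzylic methylene of the ether or at C5 or C6 instead of C2, and the new methyl group may be metalated laterally and methylated a second time. The fallback replaces the carboxylate by a stronger, removable ortho director. It sets out from acid 1. SOCl2 and then 2-amino-2-methylpropan-1-ol would give 4-(benzyloxy)-N-(1-hydroxy-2-methylpropan-2-yl)-3-methoxybenzamide F6. Cyclodehydration with SOCl2 would give 2-[4-(benzyloxy)-3-methoxyphenyl]-4,4-dimethyl-4,5-dihydro-1,3-oxazole F7. Lithiation between the oxazoline and the methoxy group (n-BuLi, THF, −45 °C) and quenching with MeI would give 2-[4-(benzyloxy)-3-methoxy-2-methylphenyl]-4,4-dimethyl-4,5-dihydro-1,3-oxazole F8. N-Methylation with MeI would give 2-[4-(benzyloxy)-3-methoxy-2-methylphenyl]-3,4,4-trimethyl-4,5-dihydro-1,3-oxazol-3-ium iodide F9. Hydrolysis (NaOH, aq. MeOH, reflux, then acid) returns to the route at acid 3.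

Step 7. The phenoxide of 11 may attack the carbonate or the internal aryl ester of 12 instead of the acyl chloride, which would scramble the acyl groups. The fallback reverses the order of assembly so that the last acylation uses the simple ring A acid chloride. It sets out from acid 10. Silylation (TBSCl, imidazole, DMF) would give tert-butyldimethylsilyl 4-[(tert-butyldimethylsilyl)oxy]-2-methylbenzoate F10. Hydrolysis of its labile silyl ester (aq. AcOH, THF) would give 4-[(tert-butyldimethylsilyl)oxy]-2-methylbenzoic acid F11. Carbodiimide coupling with phenol 11 (EDC hydrochloride, DMAP cat., CH2Cl2) would give benzyl 4-({4-[(tert-butyldimethylsilyl)oxy]-2-methylbenzoyl}oxy)-2-methylbenzoate F12. Buffered desilylation (TBAF, AcOH, THF, 0 °C) would give benzyl 4-[(4-hydroxy-2-methylbenzoyl)oxy]-2-methylbenzoate F13. Acylation of F13 with acid chloride 7, made from 5 as in step 4 (Et3N, CH2Cl2, 0 °C), returns to the route at triester 13; steps 4 and 5 are then not needed.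

Further compounds
F1 | step 8 | 4-(benzyloxy)-6-hydroxy-3-methoxy-2-methylbenzoic acid | COc1c(OCc2ccccc2)cc(O)c(C(=O)O)c1C
F2 | step 8 | 4-formyl-3-hydroxy-5-methylphenyl 4-(benzyloxy)-6-hydroxy-3-methoxy-2-methylbenzoate | COc1c(OCc2ccccc2)cc(O)c(C(=O)Oc2cc(C)c(C=O)c(O)c2)c1C
F3 | step 8 | 4-{[4-(benzyloxy)-6-hydroxy-3-methoxy-2-methylbenzoyl]oxy}-2-hydroxy-6-methylbenzoic acid | COc1c(OCc2ccccc2)cc(O)c(C(=O)Oc2cc(C)c(C(=O)O)c(O)c2)c1C
F4 | step 8 | benzyl 2,4-dihydroxy-6-methylbenzoate | Cc1cc(O)cc(O)c1C(=O)OCc1ccccc1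
F5 | step 8 | benzyl 4-[(4-{[4-(benzyloxy)-6-hydroxy-3-methoxy-2-methylbenzoyl]oxy}-2-hydroxy-6-methylbenzoyl)oxy]-2-hydroxy-6-methylbenzoate | COc1c(OCc2ccccc2)cc(O)c(C(=O)Oc2cc(C)c(C(=O)Oc3cc(C)c(C(=O)OCc4ccccc4)c(O)c3)c(O)c2)c1C
F6 | step 1 | 4-(benzyloxy)-N-(1-hydroxy-2-methylpropan-2-yl)-3-methoxybenzamide | COc1cc(C(=O)NC(C)(C)CO)ccc1OCc1ccccc1
F7 | step 1 | 2-[4-(benzyloxy)-3-methoxyphenyl]-4,4-dimethyl-4,5-dihydro-1,3-oxazole | COc1cc(C2=NC(C)(C)CO2)ccc1OCc1ccccc1
F8 | step 1 | 2-[4-(benzyloxy)-3-methoxy-2-methylphenyl]-4,4-dimethyl-4,5-dihydro-1,3-oxazole | COc1c(OCc2ccccc2)ccc(C2=NC(C)(C)CO2)c1C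
F9 | step 1 | 2-[4-(benzyloxy)-3-methoxy-2-methylphenyl]-3,4,4-trimethyl-4,5-dihydro-1,3-oxazol-3-ium iodide | COc1c(OCc2ccccc2)ccc(C2=[N+](C)C(C)(C)CO2)c1C.[I-]
F10 | step 7 | tert-butyldimethylsilyl 4-[(tert-butyldimethylsilyl)oxy]-2-methylbenzoate | Cc1cc(O[Si](C)(C)C(C)(C)C)ccc1C(=O)O[Si](C)(C)C(C)(C)C
F11 | step 7 | 4-[(tert-butyldimethylsilyl)oxy]-2-methylbenzoic acid | Cc1cc(O[Si](C)(C)C(C)(C)C)ccc1C(=O)O
F12 | step 7 | benzyl 4-({4-[(tert-butyldimethylsilyl)oxy]-2-methylbenzoyl}oxy)-2-methylbenzoate | Cc1cc(O[Si](C)(C)C(C)(C)C)ccc1C(=O)Oc1cc(C)c(C(=O)OCc2ccccc2)cc1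
F13 | step 7 | benzyl 4-[(4-hydroxy-2-methylbenzoyl)oxy]-2-methylbenzoate | Cc1cc(O)ccc1C(=O)Oc1cc(C)c(C(=O)OCc2ccccc2)cc1
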